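**Plan**

1. Numbering: left decalin C1–C10 (ring A = C1–C5, C10; ring B = C5–C10), bridge C11′–C12′, right decalin primed. RH = the right-hand unit joined through C9′: trans-decalin with 5′α-H, 9′α-H, 10′β-CH3, 4′,4′-dimethyl, 8′α-CH3 and axial 8′β-OH.
2. The retrosynthesis cuts, in order: the two ArO–S bonds; C9–CH2Ar (anti-SN2′ on a 7α-picolinate); the C8–CH3 and C4–CH3 bonds; ring A at C4=C5 (aldol, the key step); C1–C10 (Michael); C2–C3 (vinyl Grignard); C4–C12′ (Wittig).
3. The enabling feature: the bridge ends on C4 of ring A, next to the ring-fusion carbon C5 and 1,3 to the quaternary C10. This is the pattern left by aldol condensation of a 2-methyl-2-(3-oxoalkyl)cyclohexane-1,3-dione, so ring A can be closed around the bridge carbon.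
4. Forward: the chain is grown on the lactol of 8-epi-sclareolide (right decalin plus bridge) and joined to 2-methylcyclohexane-1,3-dione (ring B). Ring A is closed, C4 is methylated and C3 deoxygenated. Ring B is then converted into the 8-methyl-Δ7 unit with the 9β-benzyl group, and the hydroquinone is unveiled and sulfated.
5. Stereochemistry: C5′, C9′, C10′ come from (+)-sclareolide and C8′ from its acid epimerisation. C10 comes from L-phenylalanine in the aldol. C5 and C4 come from Li/NH3 reduction and α-face methylation under control of the C10 methyl. C7 (temporary) comes from α-epoxidation and C9 from the anti-SN2′ displacement.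
6. The axial tertiary C8′ hydroxyl is carried unprotected. It costs one extra equivalent of base or organometallic and serves as the proton source in the reductive methylation.

Key step: step 7

Remark: aryl hydrogen sulfates are normally handled as salts; the last step is written to deliver the bis(hydrogen sulfate) as drawn, by cation exchange of the pyridinium salt.

**Route**

Step 1
Reactants: 1 (+)-sclareolide
Product: 2 8-epi-sclareolide (cis-fused γ-lactone, 8′β-O, 8′α-CH3)
Conditions: H2SO4 (conc.), HCO2H, rt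
Reagents that add atoms: none
Why: Acid ionises the tertiary C8′–O bond and the carboxyl recaptures the cation from the β face to give the more stable cis-fused lactone (thermodynamic epimerisation by SN1 lactone opening and reclosure), which sets the 8′β-oxygen of the target.

Step 2
Reactants: 2 8-epi-sclareolide
Product: 3 8-epi-sclareolide lactol (anomer mixture)
Conditions: i-Bu2AlH, CH2Cl2, −78 °C; KNaC4H4O6 (aq)
Reagents that add atoms: none
Why: Partial lactone reduction with i-Bu2AlH at low temperature should stop at the aluminium hemiacetal, and the anomeric centre is of no consequence.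

Step 3
Reactants: 3 lactol
Product: 4 (E)-N-methoxy-N-methyl-4-(RH)but-2-enamide
Conditions: Ph3P=CHC(O)N(OMe)Me, toluene, 90 °C
Reagents that add atoms: N-methoxy-N-methyl-2-(triphenylphosphoranylidene)acetamide, CON(C)C(=O)C=P(c1ccccc1)(c1ccccc1)c1ccccc1
Why: Wittig olefination of the hydroxy aldehyde in equilibrium with the lactol, in which the stabilised ylide gives the E-alkene under neutral conditions and the amide is too poor an acceptor for the hindered tertiary hydroxyl to add to.

Step 4
Reactants: 4 enamide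
Product: 5 N-methoxy-N-methyl-4-(RH)butanamide
Conditions: H2 (1 atm), Pd/C, EtOAc, rt
Reagents that add atoms: none
Why: Heterogeneous hydrogenation of the disubstituted conjugated alkene, to which the amide N–O bond and the tertiary alcohol are inert at atmospheric pressure.

Step 5
Reactants: 5 Weinreb amide
Product: 6 6-(RH)hex-1-en-3-one (vinyl ketone, used crude)
Conditions: CH2=CHMgBr (3.5 equiv), THF, −20 → 0 °C; inverse quench into cold 1 M HCl
Reagents that add atoms: vinylmagnesium bromide, C=C[Mg]Br
Why: Weinreb ketone synthesis, in which the magnesium chelate holds the tetrahedral adduct until the acidic inverse quench, which also keeps the released amine protonated so that it cannot add to the enone.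

Step 6
Reactants: 6 vinyl ketone; 7 2-methylcyclohexane-1,3-dione
Product: 8 2-methyl-2-[3-oxo-6-(RH)hexyl]cyclohexane-1,3-dione
Conditions: Et3N (cat.), EtOAc, 60 °C
Reagents that add atoms: none
Why: Base-catalysed Michael addition of the acidic cyclic 1,3-dione to the vinyl ketone (first half of a Robinson annulation), which forms the C1–C10 bond and the quaternary but still prochiral C10.

Step 7
Reactants: 8 triketone
Product: 10 (10S)-10β-methyl-4-[2-(RH)ethyl]-Δ4-octalin-3,9-dione, via ketol 9 (not isolated)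
Conditions: L-phenylalanine (1 equiv), (1S)-(+)-10-camphorsulfonic acid (0.5 equiv), DMF, 30 → 70 °C
Reagents that add atoms: none
Why: The primary amino acid condenses with the side-chain carbonyl C3 and the enamine forms toward C4, whose carbon adds to one of the two diastereotopic ring carbonyls (the future C5) while the acid proton activates that carbonyl, after which ketol 9 dehydrates to the C4=C5 enone. The closest known reaction is the Hajos–Parrish–Eder–Sauer–Wiechert cyclisation of 2-methyl-2-(3-oxoalkyl)cyclohexane-1,3-diones in its phenylalanine/sulfonic acid form, the variant of choice when the nucleophilic carbon carries a substituent. Ring A closes by a 6-(enolendo)-exo-trig aldol addition. The only stereocentre that survives, C10, is set by the catalyst: the L-amino acid selects the carbonyl that leads to the (10S)-enedione (10β-methyl), and the transient C4 and C5 centres are lost on dehydration. The step needs group selectivity between the two ring carbonyls and regioselectivity for C4 over C2; the first rests on the hydrogen-bonded chair-like enamine transition state, the second is secured by the substrate, since C2 could only close a four-membered ring. The nearest chain stereocentre (C9′) is three bonds from C4 and five from C10, so it should neither help nor oppose the catalyst, and the minor C10 epimer is a diastereomer removable by chromatography or crystallisation.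

Step 8
Reactants: 10 enedione
Product: 11 C9 ethylene ketal of 10
Conditions: 2-ethyl-2-methyl-1,3-dioxolane (solvent), HOCH2CH2OH (cat.), TsOH·H2O (cat.), rt
Reagents that add atoms: 2-ethyl-2-methyl-1,3-dioxolane, CCC1(C)OCCO1
Why: Acid-catalysed transketalisation is faster at the saturated C9 carbonyl than at the conjugated, tetrasubstituted enone carbonyl, so the monoketal should form chemoselectively.

Step 9
Reactants: 11 ketal enone
Product: 13 4α-methyl-4β-[2-(RH)ethyl]-5α-H trans-decalin-3-one 9-ketal, via dilithium enolate 12 (not isolated)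
Conditions: Li (2.2 equiv), NH3 (l)/THF, −78 → −33 °C; isoprene; MeI, −78 → −33 °C; NH4Cl
Reagents that add atoms: iodomethane, CI
Why: Stork reductive alkylation, in which the enone is reduced to the C3 enolate with axial protonation of C5 (trans fusion, 5α-H, the substrate hydroxyl supplying the proton) and iodomethane then enters C4 from the α face away from the axial C10 methyl, which leaves the bridge β and axial.

Step 10
Reactants: 13 ketone
Product: 15 3-deoxy ketal, via C3 hydrazone 14 (not isolated)
Conditions: N2H4·H2O, KOH, diethylene glycol, 130 °C, then 200 °C with removal of water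
Reagents that add atoms: none
Why: Huang–Minlon Wolff–Kishner reduction of the hindered C3 carbonyl through its hydrazone, under which the ketal, the tertiary alcohol and the quaternary C4 are stable.

Step 11
Reactants: 15 ketal
Product: 16 C9 ketone
Conditions: 2 M HCl, THF, rt
Reagents that add atoms: water, O
Why: Acid hydrolysis of the dioxolane, conditions under which a tertiary alcohol does not ionise in dilute aqueous medium at room temperature.

Step 12
Reactants: 16 ketone
Product: 18 8-methyl C9 ketone (C8 epimers), via dilithium enolate 17 (not isolated)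
Conditions: LiN(i-Pr)2 (2.2 equiv), THF, −78 → −20 °C; MeI (1.2 equiv), −78 → 0 °C; NH4Cl
Reagents that add atoms: iodomethane, CI
Why: Enolate alkylation at C8, the only enolisable position of the C9 ketone because C10 is quaternary; the C8 configuration is erased in the next step.

Step 13
Reactants: 18 8-methyl ketone
Product: 21 8-methyl-Δ7-en-9-one, via bis-silyl enol ether 19 (not isolated), via silyl ether enone 20 (not isolated)
Conditions: Me3SiCl (3 equiv), LiN(i-Pr)2 (2.5 equiv), THF, −78 → 0 °C; Pd(OAc)2 (1.1 equiv), MeCN, rt → 40 °C; 1 M HCl, THF, rt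
Reagents that add atoms: none
Why: Saegusa–Ito oxidation, in which the only possible silyl enol ether is palladated at C8 by divalent palladium acetate and β-hydride elimination toward C7 gives the endocyclic α-methyl enone, the tertiary silyl ether formed alongside being cleaved in the acidic work-up.

Step 14
Reactants: 21 enone
Product: 22 7α,8α-epoxy-8β-methyl C9 ketone
Conditions: H2O2 (30% aq), NaOH (aq), MeOH, 0 °C → rt
Reagents that add atoms: hydrogen peroxide, OO
Why: Weitz–Scheffer nucleophilic epoxidation, in which hydroperoxide adds to C7 axially from the α face, anti to the axial C10 methyl, and the enolate closes to the α-epoxide.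

Step 15
Reactants: 22 epoxy ketone
Product: 24 7α-hydroxy-8-methyl-Δ8(9) allylic alcohol, via epoxy hydrazone 23 (not isolated)
Conditions: N2H4·H2O (5 equiv), AcOH (cat.), MeOH, 0 °C → rt
Reagents that add atoms: none
Why: Wharton transposition, in which the epoxy hydrazone fragments with loss of N2, the C7–O bond is untouched so the 7α-hydroxyl is retained, and the alkene moves to C8=C9.

Step 16
Reactants: 24 allylic alcohol
Product: 25 7α-picolinate
Conditions: picolinic acid, DCC, DMAP (cat.), CH2Cl2, rt
Reagents that add atoms: picolinic acid, OC(=O)c1ccccn1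
Why: Steglich esterification of the secondary allylic alcohol, which the far more hindered tertiary alcohol of RH should not undergo.

Step 17
Reactants: 26 2-(chloromethyl)-1,4-dimethoxybenzene
Product: 27 (2,5-dimethoxybenzyl)magnesium chloride (THF solution, titrated, used directly)
Conditions: Mg turnings, THF, 0 °C, slow addition
Reagents that add atoms: magnesium, [Mg]
Why: Grignard formation from a benzylic chloride, with slow addition in dilute solution to limit Wurtz homocoupling.

Step 18
Reactants: 25 picolinate; 27 benzylmagnesium chloride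
Product: 28 9β-(2,5-dimethoxybenzyl)-8-methyl-Δ7 decalin (9α-H)
Conditions: 27 (4 equiv), CuBr·SMe2 (1.5 equiv), THF, −40 → 0 °C; NH4Cl (aq)
Reagents that add atoms: none
Why: Copper-mediated anti-SN2′ allylic substitution of a picolinate, in which chelation of the pyridyl ester to magnesium activates the leaving group and the benzylcopper species attacks C9 anti to the 7α-oxygen, that is from the β face, moving the alkene to C7=C8 and setting 9β-benzyl/9α-H.

Step 19
Reactants: 28 dimethoxyarene
Product: 29 2-substituted 1,4-benzoquinone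
Conditions: (NH4)2Ce(NO3)6 (2.5 equiv), MeCN/H2O, 0 °C
Reagents that add atoms: water, O
Why: Oxidative demethylation of a 1,4-dimethoxyarene to the p-quinone by the tetravalent cerium salt, which should leave the trisubstituted alkene and the tertiary alcohol untouched at 0 °C.

Step 20
Reactants: 29 quinone
Product: 30 hydroquinone
Conditions: Na2S2O4 (aq), THF/H2O, rt, argon
Reagents that add atoms: none
Why: Two-electron dithionite reduction of the quinone to the hydroquinone, run under argon because the product is air-sensitive.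

Step 21
Reactants: 30 hydroquinone
Product: 31 target bis(hydrogen sulfate)
Conditions: SO3·pyridine (5 equiv), pyridine, rt; H2O; sulfonic acid cation-exchange resin (H+ form), 0 °C
Reagents that add atoms: sulfur trioxide–pyridine complex, [O-]S(=O)(=O)[n+]1ccccc1
Why: O-Sulfonation of both phenols with the sulfur trioxide–pyridine complex, which the axial tertiary alcohol (flanked by C9′ and 1,3-diaxial to the C10′ methyl) should not undergo at room temperature, followed by cation exchange to the acid form.

**Compound list**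

1 | (+)-sclareolide | O=C1C[C@@H]2[C@@]3(C)CCCC(C)(C)[C@@H]3CC[C@@]2(C)O1 | starting material
2 | 8-epi-sclareolide (cis-fused lactone, 8′β-O) | O=C1C[C@@H]2[C@@]3(C)CCCC(C)(C)[C@@H]3CC[C@]2(C)O1 | intermediate
3 | 8-epi-sclareolide lactol (anomer mixture) | OC1C[C@@H]2[C@@]3(C)CCCC(C)(C)[C@@H]3CC[C@]2(C)O1 | intermediate
4 | (E)-N-methoxy-N-methyl-4-(RH)but-2-enamide | CON(C)C(=O)/C=C/C[C@@H]1[C@@]2(C)CCCC(C)(C)[C@@H]2CC[C@]1(C)O | intermediate
5 | N-methoxy-N-methyl-4-(RH)butanamide | CON(C)C(=O)CCC[C@@H]1[C@@]2(C)CCCC(C)(C)[C@@H]2CC[C@]1(C)O | intermediate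
6 | 6-(RH)hex-1-en-3-one | C=CC(=O)CCC[C@@H]1[C@@]2(C)CCCC(C)(C)[C@@H]2CC[C@]1(C)O | intermediate
7 | 2-methylcyclohexane-1,3-dione | CC1C(=O)CCCC1=O | starting material
8 | 2-methyl-2-[3-oxo-6-(RH)hexyl]cyclohexane-1,3-dione | CC1(CCC(=O)CCC[C@@H]2[C@@]3(C)CCCC(C)(C)[C@@H]3CC[C@]2(C)O)C(=O)CCCC1=O | intermediate
9 | cis-fused ketol: 5β-hydroxy-10β-methyl-4-[2-(RH)ethyl]decalin-3,9-dione (C4 epimers; not isolated) | O=C1CC[C@]2(C)C(=O)CCC[C@]2(O)C1CC[C@@H]4[C@@]5(C)CCCC(C)(C)[C@@H]5CC[C@]4(C)O | intermediate
10 | (10S)-10β-methyl-4-[2-(RH)ethyl]-Δ4-octalin-3,9-dione | O=C1CC[C@]2(C)C(=O)CCCC2=C1CC[C@@H]4[C@@]5(C)CCCC(C)(C)[C@@H]5CC[C@]4(C)O | intermediate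
11 | C9 ethylene ketal of 10 | O=C1CC[C@]2(C)C3(OCCO3)CCCC2=C1CC[C@@H]4[C@@]5(C)CCCC(C)(C)[C@@H]5CC[C@]4(C)O | intermediate
12 | dilithium species: C3 lithium enolate (C3=C4, 5α-H) with lithium 8′-alkoxide (not isolated) | [Li]OC=1CC[C@]2(C)C3(OCCO3)CCC[C@H]2C=1CC[C@@H]4[C@@]5(C)CCCC(C)(C)[C@@H]5CC[C@]4(C)O[Li] | intermediate
13 | 4α,10β-dimethyl-4β-[2-(RH)ethyl]-5α-H trans-decalin-3-one 9-ethylene ketal | O=C1CC[C@]2(C)C3(OCCO3)CCC[C@H]2[C@@]1(C)CC[C@@H]4[C@@]5(C)CCCC(C)(C)[C@@H]5CC[C@]4(C)O | intermediate
14 | C3 hydrazone of 13 (not isolated) | NN=C1CC[C@]2(C)C3(OCCO3)CCC[C@H]2[C@@]1(C)CC[C@@H]4[C@@]5(C)CCCC(C)(C)[C@@H]5CC[C@]4(C)O | intermediate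
15 | 3-deoxy compound: 4α,10β-dimethyl-4β-[2-(RH)ethyl] trans-decalin 9-ethylene ketal | C1CC[C@]2(C)C3(OCCO3)CCC[C@H]2[C@@]1(C)CC[C@@H]4[C@@]5(C)CCCC(C)(C)[C@@H]5CC[C@]4(C)O | intermediate
16 | 4α,10β-dimethyl-4β-[2-(RH)ethyl] trans-decalin-9-one | C1CC[C@]2(C)C(=O)CCC[C@H]2[C@@]1(C)CC[C@@H]4[C@@]5(C)CCCC(C)(C)[C@@H]5CC[C@]4(C)O | intermediate
17 | dilithium species: C9 lithium enolate (C8=C9) of 16 with lithium 8′-alkoxide (not isolated) | C1CC[C@]2(C)C(O[Li])=CCC[C@H]2[C@@]1(C)CC[C@@H]4[C@@]5(C)CCCC(C)(C)[C@@H]5CC[C@]4(C)O[Li] | intermediate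
18 | 8-methyl derivative of 16 (C8 epimers) | C1CC[C@]2(C)C(=O)C(C)CC[C@H]2[C@@]1(C)CC[C@@H]4[C@@]5(C)CCCC(C)(C)[C@@H]5CC[C@]4(C)O | intermediate
19 | C9 trimethylsilyl enol ether (C8=C9) with 8′-O-trimethylsilyl ether (not isolated) | C1CC[C@]2(C)C(O[Si](C)(C)C)=C(C)CC[C@H]2[C@@]1(C)CC[C@@H]4[C@@]5(C)CCCC(C)(C)[C@@H]5CC[C@]4(C)O[Si](C)(C)C | intermediate
20 | 8-methyl-Δ7-en-9-one as its 8′-O-trimethylsilyl ether (not isolated) | C1CC[C@]2(C)C(=O)C(C)=CC[C@H]2[C@@]1(C)CC[C@@H]4[C@@]5(C)CCCC(C)(C)[C@@H]5CC[C@]4(C)O[Si](C)(C)C | intermediate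
21 | 4α,8,10β-trimethyl-4β-[2-(RH)ethyl]-Δ7-octalin-9-one | C1CC[C@]2(C)C(=O)C(C)=CC[C@H]2[C@@]1(C)CC[C@@H]4[C@@]5(C)CCCC(C)(C)[C@@H]5CC[C@]4(C)O | intermediate
22 | 7α,8α-epoxy-8β-methyl C9 ketone | C1CC[C@]2(C)C(=O)[C@]3(C)O[C@@H]3C[C@H]2[C@@]1(C)CC[C@@H]4[C@@]5(C)CCCC(C)(C)[C@@H]5CC[C@]4(C)O | intermediate
23 | C9 hydrazone of 22 (not isolated) | C1CC[C@]2(C)C(=NN)[C@]3(C)O[C@@H]3C[C@H]2[C@@]1(C)CC[C@@H]4[C@@]5(C)CCCC(C)(C)[C@@H]5CC[C@]4(C)O | intermediate
24 | 7α-hydroxy-8-methyl-Δ8(9) allylic alcohol | C1CC[C@]2(C)C=C(C)[C@H](O)C[C@H]2[C@@]1(C)CC[C@@H]4[C@@]5(C)CCCC(C)(C)[C@@H]5CC[C@]4(C)O | intermediate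
25 | 7α-picolinate (pyridine-2-carboxylate) of 24 | C1CC[C@]2(C)C=C(C)[C@H](OC(=O)c3ccccn3)C[C@H]2[C@@]1(C)CC[C@@H]4[C@@]5(C)CCCC(C)(C)[C@@H]5CC[C@]4(C)O | intermediate
26 | 2-(chloromethyl)-1,4-dimethoxybenzene | COc1ccc(OC)c(CCl)c1 | starting material
27 | (2,5-dimethoxybenzyl)magnesium chloride | COc1ccc(OC)c(C[Mg]Cl)c1 | intermediate
28 | 9β-(2,5-dimethoxybenzyl)-4α,8,10β-trimethyl-4β-[2-(RH)ethyl]-Δ7-octalin (5α-H, 9α-H) | C1CC[C@]2(C)[C@@H](Cc3cc(OC)ccc3OC)C(C)=CC[C@H]2[C@@]1(C)CC[C@@H]4[C@@]5(C)CCCC(C)(C)[C@@H]5CC[C@]4(C)O | intermediate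
29 | corresponding 2-substituted 1,4-benzoquinone | C1CC[C@]2(C)[C@@H](CC3=CC(=O)C=CC3=O)C(C)=CC[C@H]2[C@@]1(C)CC[C@@H]4[C@@]5(C)CCCC(C)(C)[C@@H]5CC[C@]4(C)O | intermediate
30 | corresponding hydroquinone | C1CC[C@]2(C)[C@@H](Cc3cc(O)ccc3O)C(C)=CC[C@H]2[C@@]1(C)CC[C@@H]4[C@@]5(C)CCCC(C)(C)[C@@H]5CC[C@]4(C)O | intermediate
31 | CNP0471499.2, hydroquinone bis(hydrogen sulfate) | C1CC[C@]2(C)[C@@H](Cc3cc(OS(=O)(=O)O)ccc3OS(=O)(=O)O)C(C)=CC[C@H]2[C@@]1(C)CC[C@@H]4[C@@]5(C)CCCC(C)(C)[C@@H]5CC[C@]4(C)O | target

**Summary**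

Total step count: 21. Longest linear sequence: 20 steps (steps 1–16 and 18–21 from (+)-sclareolide); step 17 is a one-step side branch.

Steps most likely to fail:

Step 18. The benzylcopper reagent must reach the β face of C9, next to the quaternary C10 and syn to its methyl. Direct SN2 displacement at C7, elimination to the diene or homocoupling of the benzyl reagent may outrun this attack. The fallback makes the C9–CH2 bond by carbonyl addition and sets C9 by hydrogen delivery. It sets out from enone 21 and Grignard reagent 27 and comes back to the route at 28. Addition of 27 to the C9 carbonyl of 21 (CeCl3, THF, −78 °C) should give the tertiary allylic alcohol F1. Babler–Dauben oxidative transposition with [C5H5NH][CrO3Cl] in CH2Cl2 should then give the transposed C7 enone F2. Luche reduction (NaBH4, CeCl3·7H2O, MeOH, −78 °C) with axial hydride delivery should give the 7β-allylic alcohol F3. Mitsunobu displacement with 2-nitrobenzenesulfonylhydrazide (PPh3, diethyl azodicarboxylate, THF, −30 °C) should give with inversion the 7α N-allyl sulfonylhydrazine F4. On warming this should lose the sulfinic acid to the allylic diazene F5, which extrudes N2 with suprafacial transfer of hydrogen to the α face of C9 and shifts the alkene to C7=C8, giving 28.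

Step 15. Hydrazone formation at the C9 carbonyl may be incomplete, because it lies between the quaternary C10 and the fully substituted epoxide carbon C8, and the vinyl diazene may be diverted to reduced or eliminated products. The fallback replaces the hydrazone fragmentation by a radical epoxide opening. It sets out from epoxy ketone 22 and comes back at 24. NaBH4 in MeOH at 0 °C should give the epoxy alcohol F6 (either C9 epimer serves). 1,1′-Thiocarbonyldiimidazole with DMAP in 1,2-dichloroethane at 70 °C should acylate only the secondary hydroxyl to the thiocarbonylimidazolide F7. Bu3SnH and AIBN in toluene at 100 °C should generate the C9 radical, which opens the epoxide at C8–O; the 7α-alkoxy radical is reduced to 24 with the C7 configuration untouched.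

Step 7. Discrimination between the two diastereotopic carbonyls may be insufficient, or enamine formation at the substituted C4 may be slow, allowing bridged aldol closure or retro-Michael cleavage to compete. The fallback gives up catalyst control and resolves C10 through the resident stereocentres of RH. It sets out from triketone 8 and comes back at 10. Cyclisation with pyrrolidine/AcOH in toluene should give 10 together with its C10 epimer F8. Reduction of the saturated C9 carbonyl of the mixture (NaBH4, EtOH, −20 °C, hydride anti to the angular methyl) should give the 9β-hydroxy enone F9 from 10 and the 9α-hydroxy enone F10 from F8. These are diastereomers with a hydroxyl next to C10 and should be separable by chromatography or crystallisation. Dess–Martin oxidation of F9 returns 10.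

**Further compounds**

F1 | step 18 | tertiary allylic alcohol: 9-hydroxy-9-(2,5-dimethoxybenzyl)-8-methyl-Δ7 (C9 configuration immaterial) | C1CC[C@]2(C)C(O)(Cc3cc(OC)ccc3OC)C(C)=CC[C@H]2[C@@]1(C)CC[C@@H]4[C@@]5(C)CCCC(C)(C)[C@@H]5CC[C@]4(C)O
F2 | step 18 | transposed enone: 9-(2,5-dimethoxybenzyl)-8-methyl-Δ8(9)-en-7-one | C1CC[C@]2(C)C(Cc3cc(OC)ccc3OC)=C(C)C(=O)C[C@H]2[C@@]1(C)CC[C@@H]4[C@@]5(C)CCCC(C)(C)[C@@H]5CC[C@]4(C)O
F3 | step 18 | 7β-allylic alcohol of F2 | C1CC[C@]2(C)C(Cc3cc(OC)ccc3OC)=C(C)[C@@H](O)C[C@H]2[C@@]1(C)CC[C@@H]4[C@@]5(C)CCCC(C)(C)[C@@H]5CC[C@]4(C)O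
F4 | step 18 | 7α N-allyl-N-(2-nitrobenzenesulfonyl)hydrazine | C1CC[C@]2(C)C(Cc3cc(OC)ccc3OC)=C(C)[C@H](N(N)S(=O)(=O)c3ccccc3[N+](=O)[O-])C[C@H]2[C@@]1(C)CC[C@@H]4[C@@]5(C)CCCC(C)(C)[C@@H]5CC[C@]4(C)O
F5 | step 18 | 7α allylic diazene | C1CC[C@]2(C)C(Cc3cc(OC)ccc3OC)=C(C)[C@H](N=N)C[C@H]2[C@@]1(C)CC[C@@H]4[C@@]5(C)CCCC(C)(C)[C@@H]5CC[C@]4(C)O
F6 | step 15 | 7α,8α-epoxy-9-hydroxy compound (C9 epimer immaterial) | C1CC[C@]2(C)C(O)[C@]3(C)O[C@@H]3C[C@H]2[C@@]1(C)CC[C@@H]4[C@@]5(C)CCCC(C)(C)[C@@H]5CC[C@]4(C)O
F7 | step 15 | C9 O-(imidazol-1-ylthiocarbonyl) derivative of F6 | C1CC[C@]2(C)C(OC(=S)n3ccnc3)[C@]3(C)O[C@@H]3C[C@H]2[C@@]1(C)CC[C@@H]4[C@@]5(C)CCCC(C)(C)[C@@H]5CC[C@]4(C)O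
F8 | step 7 | C10 epimer of 10 (10α-methyl) | O=C1CC[C@@]2(C)C(=O)CCCC2=C1CC[C@@H]4[C@@]5(C)CCCC(C)(C)[C@@H]5CC[C@]4(C)O
F9 | step 7 | 9β-hydroxy enone from 10 (hydroxyl cis to the 10β-methyl) | O=C1CC[C@]2(C)[C@@H](O)CCCC2=C1CC[C@@H]4[C@@]5(C)CCCC(C)(C)[C@@H]5CC[C@]4(C)O
F10 | step 7 | 9α-hydroxy enone from F8 (hydroxyl cis to the 10α-methyl) | O=C1CC[C@@]2(C)[C@H](O)CCCC2=C1CC[C@@H]4[C@@]5(C)CCCC(C)(C)[C@@H]5CC[C@]4(C)O
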